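Ring A is cut into two open-chain partners, a vinylketene released from 1-diazo-3-methoxybut-3-en-2-one and a methoxy ynol ether that already carries the chromene on a silylated propargylic carbinol. The feature exploited is the alternating oxygenation of ring A around its acyl-bearing carbon C1: the C2 hydroxyl comes from the ketene carbonyl, the C6 methoxy from the ynol ether carbon and the C4 methoxy from the methoxyvinyl carbon, so the three oxygens never need to be told apart. A single light-then-heat benzannulation forms four ring A bonds and closes the ring; desilylation and oxidation of the carbinol to the diaryl ketone then give the target.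

Key step: step 7

Remark on the chemistry: the carbinol carbon of the ynol ether is carried as the racemate because it becomes the ketone carbon. The phenol is protected as a triisopropylsilyl ether (stable to the lithium bases of step 4) and the carbinol as a triethylsilyl ether (small, installed in the same flask), and both fall to fluoride in one operation. 3,5-Dihydroxybenzaldehyde is taken as the commercial arene so that the formyl group needs no redox adjustment.

Step 1
Reactants: 1 3,5-dihydroxybenzaldehyde; 2 3-chloro-3-methylbut-1-yne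
Product: 3 3-hydroxy-5-[(2-methylbut-3-yn-2-yl)oxy]benzaldehyde
Conditions: 1 (2 equiv), DBU, CuCl2·2H2O (cat.), MeCN, 0 °C
Reagents that add atoms: none
Why: Copper-catalysed propargylic etherification of a phenol with a tertiary propargylic chloride (copper acetylide ionising to an allenylidene that the phenoxide captures at the tertiary carbon) should give the aryl 1,1-dimethylpropargyl ether, and the excess of the symmetric diol 1 keeps double alkylation low.

Step 2
Reactants: 3 3-hydroxy-5-[(2-methylbut-3-yn-2-yl)oxy]benzaldehyde
Product: 6 7-hydroxy-2,2-dimethyl-2H-chromene-5-carbaldehyde, via allenylphenol 4 (not isolated), via o-quinone methide 5 (not isolated)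
Conditions: o-xylene, 140 °C
Reagents that add atoms: none
Why: Aromatic propargyl Claisen rearrangement and enolisation give allenylphenol 4, whose 1,5-hydrogen shift to o-quinone methide 5 and oxa-6π electrocyclisation close the pyran ring; migration to the ring carbon between the formyl group and the ether oxygen is expected because a meta acceptor directs towards itself and the meta hydroxyl directs to its para position.

Step 3
Reactants: 6 7-hydroxy-2,2-dimethyl-2H-chromene-5-carbaldehyde
Product: 7 2,2-dimethyl-7-[(triisopropylsilyl)oxy]-2H-chromene-5-carbaldehyde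
Conditions: i-Pr3SiCl, imidazole, DMF, rt
Reagents that add atoms: chlorotriisopropylsilane, CC(C)[Si](Cl)(C(C)C)C(C)C
Why: Imidazole-mediated silylation of a phenol (silyl ether protection) should be uneventful, and the bulky aryl silyl ether is chosen to withstand the lithium methoxide and amine of step 4.

Step 4
Reactants: 7 2,2-dimethyl-7-[(triisopropylsilyl)oxy]-2H-chromene-5-carbaldehyde; 8 chloroacetaldehyde dimethyl acetal
Product: 11 racemic 5-{3-methoxy-1-[(triethylsilyl)oxy]prop-2-yn-1-yl}-2,2-dimethyl-7-[(triisopropylsilyl)oxy]-2H-chromene, via lithium methoxyacetylide 9 (not isolated), via lithium propargylic alkoxide 10 (not isolated)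
Conditions: Et2NH, n-BuLi (3 equiv per 8), THF, 0 °C, then 8; 7, −78 °C; Et3SiCl, −78 → 0 °C; NaHCO3 work-up, Et3N-deactivated SiO2
Reagents that add atoms: chlorotriethylsilane, CC[Si](Cl)(CC)CC (n-butyllithium, CCCC[Li], supplies only the lithium of 9 and 10)
Why: Double elimination and deprotonation of the chloroacetal by LiNEt2 give lithium methoxyacetylide 9, whose 1,2-addition to the aldehyde forms alkoxide 10 (new carbinol centre formed without control, racemic, removed in step 9), and O-silylation in the same flask avoids isolating the free propargylic carbinol, which is prone to acid-catalysed Meyer–Schuster rearrangement.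

Step 5
Reactants: 12 3,3-dimethoxybutan-2-one
Product: 13 3-methoxybut-3-en-2-one
Conditions: TsOH·H2O (cat.), hydroquinone (trace), neat, 130–150 °C, MeOH distilled off
Reagents that add atoms: none
Why: Acid-catalysed thermal elimination of methanol from a ketal through its oxocarbenium ion (ketal to enol ether conversion) should give the conjugated α-methoxy enone, driven by removal of methanol.

Step 6
Reactants: 13 3-methoxybut-3-en-2-one
Product: 15 1-diazo-3-methoxybut-3-en-2-one, via trifluoroacetyl diketone 14 (not isolated)
Conditions: LiN(SiMe3)2, THF, −78 °C; CF3CO2CH2CF3; then 4-AcNHC6H4SO2N3, Et3N, H2O, MeCN, rt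
Reagents that add atoms: 4-acetamidobenzenesulfonyl azide, CC(=O)Nc1ccc(S(=O)(=O)N=[N+]=[N-])cc1 (the two diazo nitrogens); 2,2,2-trifluoroethyl trifluoroacetate, O=C(OCC(F)(F)F)C(F)(F)F (trifluoroacetyl group of 14 only, lost again)
Why: Detrifluoroacetylative diazo transfer (a Regitz-type transfer with a trifluoroacetyl activating group): the kinetic enolate at the only enolisable position undergoes Claisen condensation to diketone 14, and sulfonyl azide transfer with loss of the trifluoroacetyl group should give the α′-diazo enone.

Step 7
Reactants: 11 racemic 5-{3-methoxy-1-[(triethylsilyl)oxy]prop-2-yn-1-yl}-2,2-dimethyl-7-[(triisopropylsilyl)oxy]-2H-chromene; 15 1-diazo-3-methoxybut-3-en-2-one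
Product: 20 racemic 2-{[2,2-dimethyl-7-(triisopropylsilyloxy)-2H-chromen-5-yl](triethylsilyloxy)methyl}-3,5-dimethoxyphenol, via vinylketene 16 (not isolated), via vinylcyclobutenone 17 (not isolated), via dienylketene 18 (not isolated), via cyclohexadienone 19 (not isolated)
Conditions: 15 (2 equiv, in portions), degassed PhMe, LEDs 400–440 nm, rt; then 80 °C, dark
Reagents that add atoms: none
Why: Selective excitation of the diazo n→π* band of 15 triggers a Wolff rearrangement (1,2-shift of the methoxyvinyl carbon with loss of N2) to vinylketene 16, which the polarised ynol ether 11 should capture in a regiospecific (2+2) cycloaddition, its nucleophilic carbinol-bearing carbon bonding to the ketene carbonyl carbon and its methoxy-bearing carbon to the ketene α-carbon, to give cyclobutenone 17. At 80 °C 17 should open by 4π electrocyclic cleavage to dienylketene 18, whose 6π electrocyclisation (bond between the ketene carbon and the terminal CH2) closes ring A as cyclohexadienone 19, and enolisation delivers phenol 20. The closest known reaction type is the Danheiser benzannulation of α,β-unsaturated α′-diazo ketones with alkoxyalkynes, which gives resorcinol monoethers. No stereocentre is created: the carbinol centre is carried through unchanged as the racemate and the ring stereocentre of 17 is erased on ring opening. The step needs regioselectivity in the (2+2) event, secured by the donor polarisation of the ynol ether, and chemoselectivity for the alkyne over the chromene alkene, secured by the far higher nucleophilicity of the ynol ether. Long-wavelength light is chosen because the 2H-chromene absorbs only below about 350 nm and would otherwise ring-open photochemically, and the methoxy ynol ether has no retro-ene pathway at 80 °C.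

Step 8
Reactants: 20 racemic 2-{[2,2-dimethyl-7-(triisopropylsilyloxy)-2H-chromen-5-yl](triethylsilyloxy)methyl}-3,5-dimethoxyphenol
Product: 21 racemic 2-[hydroxy(7-hydroxy-2,2-dimethyl-2H-chromen-5-yl)methyl]-3,5-dimethoxyphenol
Conditions: Bu4NF, AcOH (1:1), THF, 0 °C → rt
Reagents that add atoms: none
Why: Fluoride cleavage of both Si–O bonds (silyl ether deprotection) is buffered with acetic acid so that no ring A phenoxide can expel the doubly benzylic oxygen, and any silyl migration between the neighbouring oxygens of 20 is inconsequential because every silyl group is removed.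

Step 9
Reactants: 21 racemic 2-[hydroxy(7-hydroxy-2,2-dimethyl-2H-chromen-5-yl)methyl]-3,5-dimethoxyphenol
Product: 22 (2-hydroxy-4,6-dimethoxyphenyl)(7-hydroxy-2,2-dimethyl-2H-chromen-5-yl)methanone
Conditions: activated MnO2 (excess), EtOAc, rt
Reagents that add atoms: none
Why: MnO2 oxidation of a benzylic alcohol should convert the doubly benzylic carbinol selectively into the hydrogen-bonded 2-hydroxybenzophenone, which removes the racemic centre, while the phenols, aryl ethers and chromene alkene are inert under these neutral conditions.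

Compound list
1 | 3,5-dihydroxybenzaldehyde | O=Cc1cc(O)cc(O)c1 | starting material
2 | 3-chloro-3-methylbut-1-yne | C#CC(C)(C)Cl | starting material
3 | 3-hydroxy-5-[(2-methylbut-3-yn-2-yl)oxy]benzaldehyde | C#CC(C)(C)Oc1cc(O)cc(C=O)c1 | intermediate
4 | 3,5-dihydroxy-2-(3-methylbuta-1,2-dien-1-yl)benzaldehyde (allenylphenol) | CC(C)=C=Cc1c(O)cc(O)cc1C=O | intermediate
5 | (6Z)-3-hydroxy-6-(3-methylbut-2-en-1-ylidene)-5-oxocyclohexa-1,3-diene-1-carbaldehyde (o-quinone methide) | O=C1C=C(O)C=C(C=O)/C1=C/C=C(C)C | intermediate
6 | 7-hydroxy-2,2-dimethyl-2H-chromene-5-carbaldehyde | O=Cc1cc(O)cc2c1C=CC(C)(C)O2 | intermediate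
7 | 2,2-dimethyl-7-[(triisopropylsilyl)oxy]-2H-chromene-5-carbaldehyde | O=Cc1cc(O[Si](C(C)C)(C(C)C)C(C)C)cc2c1C=CC(C)(C)O2 | intermediate
8 | chloroacetaldehyde dimethyl acetal (2-chloro-1,1-dimethoxyethane) | COC(CCl)OC | starting material
9 | lithium methoxyacetylide | COC#C[Li] | intermediate
10 | racemic lithium 1-{2,2-dimethyl-7-[(triisopropylsilyl)oxy]-2H-chromen-5-yl}-3-methoxyprop-2-yn-1-olate | COC#CC(O[Li])c1cc(O[Si](C(C)C)(C(C)C)C(C)C)cc2c1C=CC(C)(C)O2 | intermediate
11 | racemic 5-{3-methoxy-1-[(triethylsilyl)oxy]prop-2-yn-1-yl}-2,2-dimethyl-7-[(triisopropylsilyl)oxy]-2H-chromene | COC#CC(O[Si](CC)(CC)CC)c1cc(O[Si](C(C)C)(C(C)C)C(C)C)cc2c1C=CC(C)(C)O2 | intermediate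
12 | 3,3-dimethoxybutan-2-one | CC(=O)C(C)(OC)OC | starting material
13 | 3-methoxybut-3-en-2-one | C=C(OC)C(C)=O | intermediate
14 | 1,1,1-trifluoro-5-methoxyhex-5-ene-2,4-dione | C=C(OC)C(=O)CC(=O)C(F)(F)F | intermediate
15 | 1-diazo-3-methoxybut-3-en-2-one | C=C(OC)C(=O)C=[N+]=[N-] | intermediate
16 | 3-methoxybuta-1,3-dien-1-one (vinylketene) | C=C(OC)C=C=O | intermediate
17 | 2-{[2,2-dimethyl-7-(triisopropylsilyloxy)-2H-chromen-5-yl](triethylsilyloxy)methyl}-3-methoxy-4-(1-methoxyethenyl)cyclobut-2-en-1-one, racemic mixture of diastereomers | C=C(OC)C1C(=O)C(C(O[Si](CC)(CC)CC)c2cc(O[Si](C(C)C)(C(C)C)C(C)C)cc3c2C=CC(C)(C)O3)=C1OC | intermediate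
18 | racemic (3E)-2-{[2,2-dimethyl-7-(triisopropylsilyloxy)-2H-chromen-5-yl](triethylsilyloxy)methyl}-3,5-dimethoxyhexa-1,3,5-trien-1-one (dienylketene) | C=C(OC)/C=C(OC)\C(=C=O)C(O[Si](CC)(CC)CC)c1cc(O[Si](C(C)C)(C(C)C)C(C)C)cc2c1C=CC(C)(C)O2 | intermediate
19 | racemic 2-{[2,2-dimethyl-7-(triisopropylsilyloxy)-2H-chromen-5-yl](triethylsilyloxy)methyl}-3,5-dimethoxycyclohexa-2,4-dien-1-one | O=C1CC(OC)=CC(OC)=C1C(O[Si](CC)(CC)CC)c2cc(O[Si](C(C)C)(C(C)C)C(C)C)cc3c2C=CC(C)(C)O3 | intermediate
20 | racemic 2-{[2,2-dimethyl-7-(triisopropylsilyloxy)-2H-chromen-5-yl](triethylsilyloxy)methyl}-3,5-dimethoxyphenol | COc1cc(O)c(C(O[Si](CC)(CC)CC)c2cc(O[Si](C(C)C)(C(C)C)C(C)C)cc3c2C=CC(C)(C)O3)c(OC)c1 | intermediate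
21 | racemic 2-[hydroxy(7-hydroxy-2,2-dimethyl-2H-chromen-5-yl)methyl]-3,5-dimethoxyphenol | COc1cc(O)c(C(O)c2cc(O)cc3c2C=CC(C)(C)O3)c(OC)c1 | intermediate
22 | (2-hydroxy-4,6-dimethoxyphenyl)(7-hydroxy-2,2-dimethyl-2H-chromen-5-yl)methanone | COc1cc(O)c(C(=O)c2cc(O)cc3c2C=CC(C)(C)O3)c(OC)c1 | target

Total step count: 9.
Longest linear sequence: 7 steps (1 → 3 → 6 → 7 → 11 → 20 → 21 → 22; steps 1, 2, 3, 4, 7, 8, 9). The diazoketone branch (steps 5 and 6) joins at step 7.

Steps most likely to fail

Step 7. The Wolff rearrangement may be inefficient at long wavelength, the vinylketene may dimerise faster than the hindered ynol ether captures it, or residual light absorption may damage the chromene. The fallback generates the same vinylketene thermally and without a diazo compound. It sets out from 8: NaNH2 in liquid NH3 should give methoxyacetylene F1, and (2+2) cycloaddition of F1 with dichloroketene (from Cl3CCOCl and Zn(Cu) in Et2O) should give 4,4-dichloro-3-methoxycyclobut-2-en-1-one F2. Reductive dechlorination (Zn, AcOH, TMEDA, EtOH) should give 3-methoxycyclobut-2-en-1-one F3. Heating F3 with 11 in toluene at 80–110 °C opens the cyclobutenone by 4π electrocyclic cleavage to 16, and the cascade through 17, 18 and 19 then runs in the dark. The fallback comes back to the route at 20.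

Step 2. The sigmatropic shift may show poor regioselectivity, with migration to the ring carbon between the two oxygens, and the free hydroxy aldehyde may degrade on heating. The fallback replaces electronic bias by steric blocking and sets out from 3. Silylation (i-Pr3SiCl, imidazole, DMF) should give 3-[(2-methylbut-3-yn-2-yl)oxy]-5-[(triisopropylsilyl)oxy]benzaldehyde F4, in which the bulky silyl ether flanks the unwanted ortho carbon. Heating F4 in o-xylene at 140 °C should then run the same cascade through 3-hydroxy-2-(3-methylbuta-1,2-dien-1-yl)-5-[(triisopropylsilyl)oxy]benzaldehyde F5 and the silylated o-quinone methide (6Z)-6-(3-methylbut-2-en-1-ylidene)-5-oxo-3-[(triisopropylsilyl)oxy]cyclohexa-1,3-diene-1-carbaldehyde F6. The fallback comes back to the route at 7.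

Step 8. Fluoride or adventitious base may ionise the doubly benzylic C–O bond next to the free ring A phenol (o-quinone methide formation), leading to oligomers before or after the silyl groups are lost. The fallback oxidises before any fluoride is used and sets out from 20. DDQ in CH2Cl2 with pH 7 buffer at 0 °C should abstract hydride from the electron-rich doubly benzylic silyl ether and, after loss of the silyl group to water, give (2-hydroxy-4,6-dimethoxyphenyl){2,2-dimethyl-7-[(triisopropylsilyl)oxy]-2H-chromen-5-yl}methanone F7, which can no longer ionise. Bu4NF in THF at 0 °C then removes the aryl silyl ether. The fallback bypasses 21 and comes back to the route at 22.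

Further compounds
F1 | step 7 | methoxyacetylene | COC#C
F2 | step 7 | 4,4-dichloro-3-methoxycyclobut-2-en-1-one | COC1=CC(=O)C1(Cl)Cl
F3 | step 7 | 3-methoxycyclobut-2-en-1-one | COC1=CC(=O)C1
F4 | step 2 | 3-[(2-methylbut-3-yn-2-yl)oxy]-5-[(triisopropylsilyl)oxy]benzaldehyde | C#CC(C)(C)Oc1cc(O[Si](C(C)C)(C(C)C)C(C)C)cc(C=O)c1
F5 | step 2 | 3-hydroxy-2-(3-methylbuta-1,2-dien-1-yl)-5-[(triisopropylsilyl)oxy]benzaldehyde | CC(C)=C=Cc1c(O)cc(O[Si](C(C)C)(C(C)C)C(C)C)cc1C=O
F6 | step 2 | (6Z)-6-(3-methylbut-2-en-1-ylidene)-5-oxo-3-[(triisopropylsilyl)oxy]cyclohexa-1,3-diene-1-carbaldehyde | O=C1C=C(O[Si](C(C)C)(C(C)C)C(C)C)C=C(C=O)/C1=C/C=C(C)C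
F7 | step 8 | (2-hydroxy-4,6-dimethoxyphenyl){2,2-dimethyl-7-[(triisopropylsilyl)oxy]-2H-chromen-5-yl}methanone | COc1cc(O)c(C(=O)c2cc(O[Si](C(C)C)(C(C)C)C(C)C)cc3c2C=CC(C)(C)O3)c(OC)c1
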